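**Plan**

- Retrosynthesis: the two N–H groups are masked as N-Boc helpers. The cyclohexene (C1 = CH–aryl, C2=C3(CH3), C4, C5, C6 = quaternary carbon) is then cut at C1–C6 and C4–C5, which gives two copies of one monomer, 5-[(E)-3-methylbuta-1,3-dienyl]-3-(1,1-dimethylallyl)indole.
- Enabling feature: ring atoms C1–C4 with the C1 aryl and the 3-methyl are one aryl-diene unit. C5–C6 with the 6-methyl and the 6-arylvinyl group are the isopropenyl C=C of a second, identical unit, so the target is a 4-vinylcyclohexene, a head-to-head [4+2] homodimer.
- The monomer is cut at the aryl–dienyl bond (Suzuki–Miyaura) and at the indole C3–C(CH3)2 bond, back to 5-bromoisatin and prenyl bromide.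
- Forward order: quaternary C(CH3)2–vinyl group on C3 (Barbier), indole aromatized by reduction, diene attached, N-Boc on, cyclohexene closed (C4–C5 first, then C1–C6 as the ring-closing bond), N-Boc off.
- Stereochemistry: C1 (R) and C6 (S) arise together in the ring closure. The chiral counteranion of the photocatalyst sets the absolute sense, and the exo position of the arylvinyl group sets it trans to the C1 aryl. The E alkenes come from syn-hydroboration and stereoretentive coupling.

Key step: step 6

Assumption: IDPi denotes a BINOL-derived imidodiphosphorimidate anion (3,3'-aryl = 3,5-(CF3)2C6H3, N-SO2CF3); which of its enantiomers leads to the (1R,6S) dimer cannot be predicted with confidence, so the choice is to be settled by a calibration run.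

**Route**

Step 1
Reactants: 1 5-bromoisatin; 2 prenyl bromide (1-bromo-3-methylbut-2-ene)
Product: 3 rac-5-bromo-3-hydroxy-3-(2-methylbut-3-en-2-yl)indolin-2-one
Conditions: indium powder (In), THF/H2O 1:1, 23 °C
Reagents that add atoms: none
Why: Barbier-type indium-mediated allylation, in which the prenylindium species should add to the electrophilic C3 ketone through a six-membered cyclic transition state at its γ-carbon (SE2'), so that the quaternary C(CH3)2–CH=CH2 group is delivered directly; the new carbinol centre forms as a racemate and is erased in step 2.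

Step 2
Reactants: 3 rac-5-bromo-3-hydroxy-3-(2-methylbut-3-en-2-yl)indolin-2-one
Product: 5 5-bromo-3-(2-methylbut-3-en-2-yl)-1H-indole, via indolin-3-ol 4 (not isolated)
Conditions: LiAlH4, THF, 0 to 45 °C; then aq. NH4Cl work-up
Reagents that add atoms: none
Why: Reductive aromatization of a 3-substituted dioxindole with LiAlH4, in which hydride should take the lactam carbonyl down to the CH2 of indolin-3-ol 4, which loses water across C2–C3 on the mildly acidic work-up to give the indole, while the isolated vinyl group and, at this moderate temperature, the aryl bromide should not be attacked.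

Step 3
Reactants: 6 2-methylbut-1-en-3-yne
Product: 7 4,4,5,5-tetramethyl-2-[(1E)-3-methylbuta-1,3-dien-1-yl]-1,3,2-dioxaborolane
Conditions: HBpin, Cp2Zr(H)Cl (5 mol %), Et3N (10 mol %), neat, 50 °C
Reagents that add atoms: pinacolborane (HBpin), [H]B1OC(C)(C)C(C)(C)O1
Why: Zirconium-catalysed hydroboration of a terminal alkyne, in which syn addition of H–B across the C≡C bond should place boron on the terminal carbon and fix the E geometry, the alkyne reacting well before the 1,1-disubstituted alkene.

Step 4
Reactants: 5 5-bromo-3-(2-methylbut-3-en-2-yl)-1H-indole; 7 4,4,5,5-tetramethyl-2-[(1E)-3-methylbuta-1,3-dien-1-yl]-1,3,2-dioxaborolane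
Product: 8 5-[(1E)-3-methylbuta-1,3-dien-1-yl]-3-(2-methylbut-3-en-2-yl)-1H-indole
Conditions: Pd(dppf)Cl2 (3 mol %), K3PO4, 1,4-dioxane/H2O 5:1, 60 °C, degassed
Reagents that add atoms: none
Why: Suzuki–Miyaura coupling, in which oxidative addition of zerovalent palladium into the aryl bromide, transmetalation of the alkenyl boronate and reductive elimination should proceed with retention of the E geometry, the free N–H and the hindered 1,1-dimethylallyl group being tolerated at this mild temperature.

Step 5
Reactants: 8 5-[(1E)-3-methylbuta-1,3-dien-1-yl]-3-(2-methylbut-3-en-2-yl)-1H-indole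
Product: 9 tert-butyl 5-[(1E)-3-methylbuta-1,3-dien-1-yl]-3-(2-methylbut-3-en-2-yl)-1H-indole-1-carboxylate
Conditions: Boc2O, DMAP (10 mol %), MeCN, 23 °C
Reagents that add atoms: di-tert-butyl dicarbonate (Boc2O), CC(C)(C)OC(=O)OC(=O)OC(C)(C)C
Why: DMAP-catalysed N-acylation of the indole should install the electron-withdrawing carbamate that serves as a helper in step 6 (it prevents N–H deprotonation of the radical cation and oxidation at nitrogen) and is removed in step 7.

Step 6
Reactants: 9 tert-butyl 5-[(1E)-3-methylbuta-1,3-dien-1-yl]-3-(2-methylbut-3-en-2-yl)-1H-indole-1-carboxylate (two molecules)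
Product: 11 tert-butyl 5-[(1R,6S)-6-{(E)-2-[1-(tert-butoxycarbonyl)-3-(2-methylbut-3-en-2-yl)-1H-indol-5-yl]ethenyl}-3,6-dimethylcyclohex-2-en-1-yl]-3-(2-methylbut-3-en-2-yl)-1H-indole-1-carboxylate, via open-chain bis-allylic radical cation 10 (not isolated)
Conditions: 9-mesitylthioxanthylium IDPi salt (3 mol %; anion enantiomer chosen for the (1R,6S) dimer), CH2Cl2, −78 °C, green LEDs (525 nm), argon
Reagents that add atoms: none
Why: Proposed new method: photoexcited thioxanthylium should oxidize the aryl-diene π-system of 9 to its radical cation, held in CH2Cl2 at low temperature as a contact ion pair with the confined chiral anion; attack of the CH2 terminus of a neutral molecule of 9 on the unsubstituted CH2 terminus of this radical cation joins C4 to C5 and gives the open-chain bis-allylic radical cation 10, which closes the C1–C6 bond and hands its hole to the next molecule of 9 (the aryl-diene is more easily oxidized than the aryl-alkene left in 11). The closest known reaction types are the cation-radical Diels–Alder reaction of electron-rich aryl alkenes with 1,3-dienes, its enantioselective form under chiral-counteranion photoredox catalysis, and the thermal head-to-head [4+2] dimerization of (E)-1-aryl-3-methylbuta-1,3-dienes; not yet shown is an aryl diene serving as both 4π and 2π partner under anion control. The cyclohexene closes in a 6-exo-trig sense: the benzylic terminus C1 of the Z-configured allyl unit bonds to the methyl-bearing carbon C6 of the other allyl unit, whose remaining C=C stays outside the ring as the (E)-arylvinyl group, which completes a formal [4+2] in which C1–C4 act as the diene. C6 and C1 are created together in this closure: the chiral anion covers one face of the cationic terminus C6 and so should fix its configuration as S, and C1 should follow as R because a chair-like closure places the bulky arylvinyl group of C6 exo, away from the C1 aryl group (aryl trans to arylvinyl, the sense expected also for the thermal dimerization). The step needs head-to-head [4+2] closure in preference to [2+2] or [4+4] closure and needs the two 1,1-dimethylallyl groups to stay out; the 3-methyl group (s-cis conformer accessible, tertiary allylic cation at C6), the strain of a cyclobutane with two adjacent quaternary carbons (which, if formed, should ring-expand under the same hole catalysis) and the high oxidation potential of the isolated vinyl groups should secure this.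

Step 7
Reactants: 11 tert-butyl 5-[(1R,6S)-6-{(E)-2-[1-(tert-butoxycarbonyl)-3-(2-methylbut-3-en-2-yl)-1H-indol-5-yl]ethenyl}-3,6-dimethylcyclohex-2-en-1-yl]-3-(2-methylbut-3-en-2-yl)-1H-indole-1-carboxylate
Product: 12 5-[(1R,6S)-3,6-dimethyl-6-{(E)-2-[3-(2-methylbut-3-en-2-yl)-1H-indol-5-yl]ethenyl}cyclohex-2-en-1-yl]-3-(2-methylbut-3-en-2-yl)-1H-indole
Conditions: K2CO3 (0.3 equiv), MeOH/THF 3:1, 23 °C
Reagents that add atoms: none
Why: Base-catalysed methanolysis of an N-acyl indole (transacylation to methoxide, the indolide being a good leaving group) should remove both Boc groups at room temperature without acid or heat, so that the acid-sensitive 1,1-dimethylallyl indoles and the two stereocentres, neither of which can epimerize under base, stay untouched.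

**Compound list**

1 | 5-bromoisatin (5-bromo-1H-indole-2,3-dione) | O=C1Nc2ccc(Br)cc2C1=O | starting material
2 | prenyl bromide (1-bromo-3-methylbut-2-ene) | CC(C)=CCBr | starting material
3 | rac-5-bromo-3-hydroxy-3-(2-methylbut-3-en-2-yl)indolin-2-one | C=CC(C)(C)C1(O)C(=O)Nc2ccc(Br)cc12 | intermediate
4 | rac-5-bromo-3-(2-methylbut-3-en-2-yl)indolin-3-ol (not isolated) | C=CC(C)(C)C1(O)CNc2ccc(Br)cc12 | intermediate
5 | 5-bromo-3-(2-methylbut-3-en-2-yl)-1H-indole | C=CC(C)(C)c1c[nH]c2ccc(Br)cc12 | intermediate
6 | 2-methylbut-1-en-3-yne | C=C(C)C#C | starting material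
7 | 4,4,5,5-tetramethyl-2-[(1E)-3-methylbuta-1,3-dien-1-yl]-1,3,2-dioxaborolane | C=C(C)/C=C/B1OC(C)(C)C(C)(C)O1 | intermediate
8 | 5-[(1E)-3-methylbuta-1,3-dien-1-yl]-3-(2-methylbut-3-en-2-yl)-1H-indole (monomer) | C=CC(C)(C)c1c[nH]c2ccc(/C=C/C(C)=C)cc12 | intermediate
9 | tert-butyl 5-[(1E)-3-methylbuta-1,3-dien-1-yl]-3-(2-methylbut-3-en-2-yl)-1H-indole-1-carboxylate (N-Boc monomer) | C=CC(C)(C)c1cn(C(=O)OC(C)(C)C)c2ccc(/C=C/C(C)=C)cc12 | intermediate
10 | open-chain bis-allylic radical cation from two molecules of 9 joined CH2 to CH2 (E-arylallyl cation at the methyl-bearing carbon, Z-allyl radical at the benzylic carbon; not isolated) | C=CC(C)(C)c1cn(C(=O)OC(C)(C)C)c2ccc([CH]/C=C(/C)CC[C+](C)/C=C/c3ccc4n(C(=O)OC(C)(C)C)cc(C(C)(C)C=C)c4c3)cc12 | intermediate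
11 | tert-butyl 5-[(1R,6S)-6-{(E)-2-[1-(tert-butoxycarbonyl)-3-(2-methylbut-3-en-2-yl)-1H-indol-5-yl]ethenyl}-3,6-dimethylcyclohex-2-en-1-yl]-3-(2-methylbut-3-en-2-yl)-1H-indole-1-carboxylate (bis-Boc dimer) | C=CC(C)(C)c1cn(C(=O)OC(C)(C)C)c2ccc(/C=C/[C@]3(C)CCC(C)=C[C@H]3c3ccc4n(C(=O)OC(C)(C)C)cc(C(C)(C)C=C)c4c3)cc12 | intermediate
12 | 5-[(1R,6S)-3,6-dimethyl-6-{(E)-2-[3-(2-methylbut-3-en-2-yl)-1H-indol-5-yl]ethenyl}cyclohex-2-en-1-yl]-3-(2-methylbut-3-en-2-yl)-1H-indole | C=CC(C)(C)c1c[nH]c2ccc(/C=C/[C@]3(C)CCC(C)=C[C@H]3c3ccc4[nH]cc(C(C)(C)C=C)c4c3)cc12 | target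

**Step count and risks**

Total step count: 7. Longest linear sequence: 6 steps (steps 1, 2, 4, 5, 6 and 7, from 5-bromoisatin); step 3 is a one-step side branch.

Steps most likely to fail:

1. Step 6 (key step, proposed new method). What may go wrong: weak face discrimination by the ion pair in the ring-closing event, or diversion of the radical cation into cyclobutane formation or chain oligomerization. Fallback with known chemistry, setting out from 8 and coming back to the route at 12: the unprotected monomer 8 is heated as a concentrated, degassed toluene solution with a little BHT at about 120 °C. Thermal Diels–Alder homodimerization of (E)-1-aryl-3-methylbuta-1,3-dienes is a known reaction and should give the racemic head-to-head trans dimer, that is 12 together with its mirror image 5-[(1S,6R)-3,6-dimethyl-6-{(E)-2-[3-(2-methylbut-3-en-2-yl)-1H-indol-5-yl]ethenyl}cyclohex-2-en-1-yl]-3-(2-methylbut-3-en-2-yl)-1H-indole F1. Preparative HPLC on a polysaccharide chiral stationary phase should then separate 12 from F1. Steps 5 and 7 are then not needed.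

2. Step 2. What may go wrong: hydride attack on the C–Br bond, with loss of the halogen that step 4 needs, while the doubly deprotonated hydroxy-lactam is reduced only slowly. Fallback, setting out from 3 and coming back at 8: the order of coupling and reduction is reversed. Suzuki–Miyaura coupling of 3 with 7 under the conditions of step 4 should give the dienyl dioxindole rac-3-hydroxy-5-[(1E)-3-methylbuta-1,3-dien-1-yl]-3-(2-methylbut-3-en-2-yl)indolin-2-one F2. LiAlH4 in THF, which can now be used at reflux because no halogen is left, should reduce it through rac-5-[(1E)-3-methylbuta-1,3-dien-1-yl]-3-(2-methylbut-3-en-2-yl)indolin-3-ol F3 (not isolated) to monomer 8.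

3. Step 4. What may go wrong: loss of boronate 7 by protodeboronation or polymerization under aqueous base before transmetalation. Fallback, setting out from 5 and coming back at 8: Mizoroki–Heck reaction of 5 with an excess of isoprene (Pd(OAc)2, P(o-tol)3, K2CO3, DMF, 90 °C, sealed vessel). Aryl–palladium insertion at the unsubstituted vinyl end of isoprene and β-hydride elimination should give the (E)-diene 8 directly, so no new compound is made on the way (entry F0).

**Further compounds**

F1 | step 6 | 5-[(1S,6R)-3,6-dimethyl-6-{(E)-2-[3-(2-methylbut-3-en-2-yl)-1H-indol-5-yl]ethenyl}cyclohex-2-en-1-yl]-3-(2-methylbut-3-en-2-yl)-1H-indole (enantiomer of 12) | C=CC(C)(C)c1c[nH]c2ccc(/C=C/[C@@]3(C)CCC(C)=C[C@@H]3c3ccc4[nH]cc(C(C)(C)C=C)c4c3)cc12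
F2 | step 2 | rac-3-hydroxy-5-[(1E)-3-methylbuta-1,3-dien-1-yl]-3-(2-methylbut-3-en-2-yl)indolin-2-one | C=CC(C)(C)C1(O)C(=O)Nc2ccc(/C=C/C(C)=C)cc12
F3 | step 2 | rac-5-[(1E)-3-methylbuta-1,3-dien-1-yl]-3-(2-methylbut-3-en-2-yl)indolin-3-ol (not isolated) | C=CC(C)(C)C1(O)CNc2ccc(/C=C/C(C)=C)cc12
F0 | step 4 | none | none
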